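I began from late times, when the intermediate and the target should have come to terms with each other, and worked back to the two set-ups.

- Sunday's: substrate 0.10 M; time 8.0 min; everything together in a closed stirred flask, run for 8.0 min
- Monday's: substrate 0.10 M; one stirred flow tank at steady state, fed with the mixture as stated, mean residence time 8.0 min

    intermediate ⇌ isomer of the product (K1 = 99, k1 = 1.38 × 10⁻⁴ s⁻¹)
    intermediate ⇌ target (K2 = 0.80, k2 = 0.0118 s⁻¹)
    substrate → intermediate (k3 = 0.00298 s⁻¹)
    substrate ⇌ dormant form (K4 = 2.9, k4 = 0.00184 s⁻¹)

1. the set-up with the highest amount of target at the outlet or at the end, in percent of the substrate put in ("none" if the first two lie within 2 percentage points) (Sunday's / Monday's / none)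
2. amount of target at the outlet or at the end, in percent of the substrate put in, Sunday's
3. amount of target at the outlet or at the end, in percent of the substrate put in, Monday's

**Pair share.** Step 2 relaxes in 0.628 min, which is far shorter than the 8.0 min of either set-up, so I treated the intermediate and the target as one pool. I called the pair share the fraction of that pool standing as target at the equilibrium of step 2, 44.4%.

**Sunday's flask.** A fraction 61.8% of the substrate leaving at first goes towards the intermediate, so after 8.0 min the pool held 55.7% of the charge, and the pair share gave 24.8%. My objection was that the dormant form returns, which makes the pool larger than I said. But its return constant, 0.0381 min⁻¹, is smaller than the 0.289 min⁻¹ of the substrate's departure, and the drain to the isomer works the other way, at 0.00460 min⁻¹, which comes to 3.68% over 8.0 min for a pool present throughout the run, whereas this pool filled during it. I kept the figure.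

**Monday's tank.** A balance that counted the return left 32.2% of the feed as substrate, so the pool received 46.0%, and the pair share gave 20.4%. The objection was that the outflow, at 0.125 min⁻¹, competes with the back step of step 2 at 0.885 min⁻¹. That lowers c(target)/c(intermediate) from 0.80 to 0.701, so I committed to 19.0%. My choice was Sunday's, by 5.8 percentage points against a margin of 2 points.

**The forecast.** It named Sunday's, with 24.4% and 18.3%, slightly below my two figures, and concluded: “The flask wins by about 6 points.”

**The result.** The simulation gives Sunday's, with 24.4% and 18.3%. In Sunday's flask, steps 3 and 4 drew on the substrate until 12.9% of the charge stood, while step 2 shared the 32.0% of intermediate with the target, at a target share of the pool of 43.3% against the pair share of 44.4%. In Monday's tank, substrate stood at 32.2% and intermediate at 26.0%, with a target share of 41.3%. For Sunday's flask left until 80.0 min, the pair share with that drain, taking the charge as entered, reckons 30.7%, and the run stands at 30.4%.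

The numbers of this flask were drawn at random within sensible limits; the flask was simulated.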